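**Retrosynthetic overview**
1. The lactone is formed last: acid removes the acetonide and the tert-butyl ester, and the freed acrylic acid closes onto the C6 hydroxyl; the angelate is put on C8 just before.
2. The ten-membered carbocycle is closed before the lactone, by an intramolecular Nozaki–Hiyama–Kishi allylation that forms C7–C8 and sets C7 and C8 in the ring-closing step (key step, in place of ring-closing metathesis).
3. The open-chain precursor comes from an E-selective cross-metathesis (C2=C3 enone) of a west allylic bromide with an east vinyl ketone aldehyde.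
4. West fragment (C3–C7, C11–C13): (S)-glyceraldehyde acetonide, Brown (E)-crotylboration (C4, C5), acetonide migration, Baylis–Hillman reaction, bromination.
5. East fragment (C1, C2, C8–C10): (R)-lactic acid, Seebach allylation (C10), Weinreb amide, vinyl Grignard, acetylation, ozonolysis.

Assumption: the side chain /C(C)=C\C is (Z)-2-methylbut-2-enoate (angelate); atom labels follow germacrane numbering (C1 ketone, C2=C3, C4 methyl, C5 OH, C6 lactone O, C7, C8 angelate, C9, C10 acetate, C11–C13 acrylate unit), and the target is (4S,5S,6S,7R,8R,10S).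

**Route**

Step 1
Reactants: 1 (S)-2,2-dimethyl-1,3-dioxolane-4-carbaldehyde
Product: 2 (1S,2S)-1-[(4S)-2,2-dimethyl-1,3-dioxolan-4-yl]-2-methylbut-3-en-1-ol
Conditions: trans-2-butene, KOt-Bu, n-BuLi, THF, −78 to −45 °C; (−)-Ipc2BOMe, −78 °C; BF3·OEt2; then 1, −78 °C; 3 M NaOH, 30% H2O2
Reagents that add atoms: trans-2-butene C/C=C/C
Why: Brown asymmetric (E)-crotylboration through a chair Zimmerman–Traxler transition state, in which the E-crotyl geometry gives the 4,5-anti methyl/hydroxyl pair and the (+)-α-pinene-derived Ipc ligands direct attack to the Si face of the aldehyde, overriding its Felkin bias to set C5 (S) and thus the 5,6-syn diol.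

Step 2
Reactants: 2 (1S,2S)-1-[(4S)-2,2-dimethyl-1,3-dioxolan-4-yl]-2-methylbut-3-en-1-ol
Product: 3 [(4S,5S)-5-[(2S)-but-3-en-2-yl]-2,2-dimethyl-1,3-dioxolan-4-yl]methanol
Conditions: p-TsOH·H2O (5 mol %), acetone, 23 °C (equilibration; recovered 2 recycled)
Reagents that add atoms: none
Why: Acid-catalysed acetonide migration (transketalisation) under thermodynamic control favours the trans-4,5-disubstituted dioxolane across the syn-5,6-diol over the terminal dioxolane and frees the primary C7 hydroxyl without touching a stereocentre.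

Step 3
Reactants: 3 [(4S,5S)-5-[(2S)-but-3-en-2-yl]-2,2-dimethyl-1,3-dioxolan-4-yl]methanol
Product: 4 (4R,5S)-5-[(2S)-but-3-en-2-yl]-2,2-dimethyl-1,3-dioxolane-4-carbaldehyde
Conditions: TEMPO (10 mol %), PhI(OAc)2, CH2Cl2, 23 °C
Reagents that add atoms: none
Why: TEMPO/PhI(OAc)2 oxidation of the primary alcohol is neutral, spares the alkene and does not epimerise the α-alkoxy centre (the trans-dioxolane is in any case the stable epimer).

Step 4
Reactants: 4 (4R,5S)-5-[(2S)-but-3-en-2-yl]-2,2-dimethyl-1,3-dioxolane-4-carbaldehyde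
Product: 5 tert-butyl 2-{[(4S,5S)-5-[(2S)-but-3-en-2-yl]-2,2-dimethyl-1,3-dioxolan-4-yl](hydroxy)methyl}prop-2-enoate (both carbinol epimers)
Conditions: tert-butyl acrylate (3 equiv), DABCO (1 equiv), 1,4-dioxane/H2O 1:1, 23 °C, 72 h
Reagents that add atoms: tert-butyl acrylate C=CC(=O)OC(C)(C)C
Why: Morita–Baylis–Hillman reaction of an activated α-alkoxy aldehyde, whose new carbinol configuration does not matter because it is erased in step 5.

Step 5
Reactants: 5 tert-butyl 2-{[(4S,5S)-5-[(2S)-but-3-en-2-yl]-2,2-dimethyl-1,3-dioxolan-4-yl](hydroxy)methyl}prop-2-enoate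
Product: 6 tert-butyl (2Z)-2-(bromomethyl)-3-[(4S,5S)-5-[(2S)-but-3-en-2-yl]-2,2-dimethyl-1,3-dioxolan-4-yl]prop-2-enoate
Conditions: NBS, Me2S, CH2Cl2, 0 °C; then 5, 0 to 23 °C
Reagents that add atoms: N-bromosuccinimide O=C1CCC(=O)N1Br
Why: Corey–Kim-type activation of the allylic alcohol and bromide return with allylic transposition (SN2′) gives the (Z)-2-(bromomethyl)enoate, the usual outcome for Baylis–Hillman adducts, under acid-free conditions that keep the acetonide.

Step 6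
Reactants: 7 (R)-lactic acid
Product: 8 (2R,5R)-2-tert-butyl-5-methyl-1,3-dioxolan-4-one
Conditions: pivalaldehyde, p-TsOH·H2O (cat.), H2SO4 (cat.), pentane, reflux, Dean–Stark; recrystallisation at −78 °C
Reagents that add atoms: pivalaldehyde CC(C)(C)C=O
Why: Seebach acetalisation gives the cis-dioxolanone as the major, crystallisable isomer, which stores the lactate chirality at the acetal carbon (self-regeneration of stereocentres).

Step 7
Reactants: 8 (2R,5R)-2-tert-butyl-5-methyl-1,3-dioxolan-4-one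
Product: 10 (2R,5S)-2-tert-butyl-5-methyl-5-(prop-2-en-1-yl)-1,3-dioxolan-4-one, via lithium enolate 9 (not isolated)
Conditions: LiN(i-Pr)2, THF, −78 °C; allyl bromide, −78 to −20 °C
Reagents that add atoms: allyl bromide C=CCBr
Why: Seebach enolate alkylation occurs on the face opposite the tert-butyl group, so allyl replaces H with retention and sets the quaternary C10 centre (S).

Step 8
Reactants: 10 (2R,5S)-2-tert-butyl-5-methyl-5-(prop-2-en-1-yl)-1,3-dioxolan-4-one
Product: 11 (2S)-2-hydroxy-N-methoxy-N,2-dimethylpent-4-enamide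
Conditions: MeNH(OMe)·HCl, i-PrMgCl, THF, −20 to 0 °C
Reagents that add atoms: N,O-dimethylhydroxylamine hydrochloride CNOC.Cl
Why: Weinreb amide formation by aminolysis of the acetal-ester with the magnesium amide releases pivalaldehyde and the tertiary alcohol without affecting the quaternary centre.

Step 9
Reactants: 11 (2S)-2-hydroxy-N-methoxy-N,2-dimethylpent-4-enamide
Product: 12 (4S)-4-hydroxy-4-methylhepta-1,6-dien-3-one
Conditions: CH2=CHMgBr (3 equiv), THF, −78 to 0 °C; inverse quench into cold 1 M HCl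
Reagents that add atoms: vinylmagnesium bromide C=C[Mg]Br
Why: Weinreb ketone synthesis, in which the chelated tetrahedral intermediate prevents over-addition and the acidic inverse quench keeps the liberated amine from adding to the vinyl ketone.

Step 10
Reactants: 12 (4S)-4-hydroxy-4-methylhepta-1,6-dien-3-one
Product: 13 (4S)-4-methyl-3-oxohepta-1,6-dien-4-yl acetate
Conditions: Ac2O, Sc(OTf)3 (2 mol %), MeCN, −20 °C
Reagents that add atoms: acetic anhydride CC(=O)OC(C)=O
Why: Lewis acid-catalysed acylation esterifies the hindered tertiary α-hydroxy ketone at low temperature without nucleophilic amine catalysts that would add to the vinyl ketone.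

Step 11
Reactants: 13 (4S)-4-methyl-3-oxohepta-1,6-dien-4-yl acetate
Product: 15 (3S)-3-methyl-1,4-dioxohex-5-en-3-yl acetate, via secondary ozonide 14 (not isolated)
Conditions: O3, CH2Cl2, −78 °C, Sudan Red 7B end point; then Me2S, −78 to 23 °C; used at once
Reagents that add atoms: ozone [O-][O+]=O
Why: Chemoselective ozonolysis, since electrophilic ozone cleaves the isolated terminal alkene far faster than the electron-poor enone double bond.

Step 12
Reactants: 6 tert-butyl (2Z)-2-(bromomethyl)-3-[(4S,5S)-5-[(2S)-but-3-en-2-yl]-2,2-dimethyl-1,3-dioxolan-4-yl]prop-2-enoate; 15 (3S)-3-methyl-1,4-dioxohex-5-en-3-yl acetate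
Product: 16 tert-butyl (2Z)-3-[(4S,5S)-5-[(2S,3E,6S)-6-acetoxy-6-methyl-5,8-dioxooct-3-en-2-yl]-2,2-dimethyl-1,3-dioxolan-4-yl]-2-(bromomethyl)prop-2-enoate
Conditions: 6 (1 equiv), 15 (2 equiv), second-generation Hoveyda–Grubbs catalyst RuCl2(H2IMes)(=CH-C6H4-2-O-i-Pr) (10 mol %), CH2Cl2, 40 °C
Reagents that add atoms: none
Why: Olefin cross-metathesis of a terminal alkene with a vinyl ketone is E-selective, and the Ru carbene ignores the trisubstituted enoate, the allylic bromide and the aldehyde, so the C2=C3 E-enone is fixed before ring closure.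

Step 13
Reactants: 16 tert-butyl (2Z)-3-[(4S,5S)-5-[(2S,3E,6S)-6-acetoxy-6-methyl-5,8-dioxooct-3-en-2-yl]-2,2-dimethyl-1,3-dioxolan-4-yl]-2-(bromomethyl)prop-2-enoate
Product: 18 tert-butyl 2-[(1R,2R,4S,6E,8S,9S,10S)-4-acetoxy-2-hydroxy-9,10-(isopropylidenedioxy)-4,8-dimethyl-5-oxocyclodec-6-en-1-yl]prop-2-enoate, via allylchromium species 17 (not isolated)
Conditions: CrCl2 (8 equiv), THF, 23 °C, 2 mM, 16 added by syringe pump over 10 h; aqueous NH4Cl
Reagents that add atoms: none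
Why: Intramolecular Nozaki–Hiyama–Kishi (Barbier-type) allylation, a reaction type already used to close ten-membered germacranolide rings, adds γ-selectively to the aldehyde only; the tether through C5 plus allylic 1,3-strain place the aldehyde on the alkene face anti to the C6–O bond (7R), the ester-locked Z-allylchromium in a chair transition state gives the 7,8-syn adduct (8R), and the tert-butyl ester blocks lactonisation onto the new C8 alkoxide.

Step 14
Reactants: 18 tert-butyl 2-[(1R,2R,4S,6E,8S,9S,10S)-4-acetoxy-2-hydroxy-9,10-(isopropylidenedioxy)-4,8-dimethyl-5-oxocyclodec-6-en-1-yl]prop-2-enoate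
Product: 19 tert-butyl 2-[(1R,2R,4S,6E,8S,9S,10S)-4-acetoxy-9,10-(isopropylidenedioxy)-4,8-dimethyl-2-{[(2Z)-2-methylbut-2-enoyl]oxy}-5-oxocyclodec-6-en-1-yl]prop-2-enoate
Conditions: angelic acid, 2,4,6-trichlorobenzoyl chloride, Et3N, toluene, 23 °C; then 18, toluene, 80 °C
Reagents that add atoms: angelic acid C/C=C(/C)C(=O)O
Why: Yamaguchi-type mixed-anhydride esterification without DMAP acylates the secondary C8 alcohol with retention and avoids base-induced isomerisation of angelate to tiglate.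

Step 15
Reactants: 19 tert-butyl 2-[(1R,2R,4S,6E,8S,9S,10S)-4-acetoxy-9,10-(isopropylidenedioxy)-4,8-dimethyl-2-{[(2Z)-2-methylbut-2-enoyl]oxy}-5-oxocyclodec-6-en-1-yl]prop-2-enoate
Product: 21 CNP0259154.2 (4S,5S,6S,7R,8R,10S)-10-acetoxy-8-angeloyloxy-5-hydroxy-1-oxogermacra-2(E),11(13)-dien-12,6-olide, via dihydroxy acid 20 (not isolated)
Conditions: TFA/CH2Cl2/H2O 10:10:1, 0 to 23 °C; concentration; saturated aqueous NaHCO3 wash
Reagents that add atoms: none
Why: Acidolysis removes the acetonide and the tert-butyl ester in one pot, and acid-catalysed lactonisation of the freed acrylic acid onto the C6 hydroxyl gives the favoured trans-fused γ-lactone (not the δ-lactone to C5), leaving C5–OH free and no stereocentre touched.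

**Compound list**
1 | (S)-2,2-dimethyl-1,3-dioxolane-4-carbaldehyde | O=C[C@@H]1COC(C)(C)O1 | starting material
2 | (1S,2S)-1-[(4S)-2,2-dimethyl-1,3-dioxolan-4-yl]-2-methylbut-3-en-1-ol | C=C[C@H](C)[C@H](O)[C@@H]1COC(C)(C)O1 | intermediate
3 | [(4S,5S)-5-[(2S)-but-3-en-2-yl]-2,2-dimethyl-1,3-dioxolan-4-yl]methanol | C=C[C@H](C)[C@@H]1OC(C)(C)O[C@H]1CO | intermediate
4 | (4R,5S)-5-[(2S)-but-3-en-2-yl]-2,2-dimethyl-1,3-dioxolane-4-carbaldehyde | C=C[C@H](C)[C@@H]1OC(C)(C)O[C@H]1C=O | intermediate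
5 | tert-butyl 2-{[(4S,5S)-5-[(2S)-but-3-en-2-yl]-2,2-dimethyl-1,3-dioxolan-4-yl](hydroxy)methyl}prop-2-enoate (both carbinol epimers) | C=C[C@H](C)[C@@H]1OC(C)(C)O[C@H]1C(O)C(=C)C(=O)OC(C)(C)C | intermediate
6 | tert-butyl (2Z)-2-(bromomethyl)-3-[(4S,5S)-5-[(2S)-but-3-en-2-yl]-2,2-dimethyl-1,3-dioxolan-4-yl]prop-2-enoate | C=C[C@H](C)[C@@H]1OC(C)(C)O[C@H]1/C=C(\CBr)C(=O)OC(C)(C)C | intermediate
7 | (R)-lactic acid | C[C@@H](O)C(=O)O | starting material
8 | (2R,5R)-2-tert-butyl-5-methyl-1,3-dioxolan-4-one | C[C@H]1O[C@@H](C(C)(C)C)OC1=O | intermediate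
9 | lithium (2R)-2-tert-butyl-5-methyl-1,3-dioxol-4-olate (enolate of 8) | CC1=C([O-])O[C@H](C(C)(C)C)O1.[Li+] | intermediate
10 | (2R,5S)-2-tert-butyl-5-methyl-5-(prop-2-en-1-yl)-1,3-dioxolan-4-one | C=CC[C@]1(C)O[C@@H](C(C)(C)C)OC1=O | intermediate
11 | (2S)-2-hydroxy-N-methoxy-N,2-dimethylpent-4-enamide | C=CC[C@](C)(O)C(=O)N(C)OC | intermediate
12 | (4S)-4-hydroxy-4-methylhepta-1,6-dien-3-one | C=CC[C@](C)(O)C(=O)C=C | intermediate
13 | (4S)-4-methyl-3-oxohepta-1,6-dien-4-yl acetate | C=CC[C@](C)(OC(C)=O)C(=O)C=C | intermediate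
14 | (2S)-2-methyl-3-oxo-1-(1,2,4-trioxolan-3-yl)pent-4-en-2-yl acetate (secondary ozonide; ring carbon unassigned) | C=CC(=O)[C@@](C)(OC(C)=O)CC1OCOO1 | intermediate
15 | (3S)-3-methyl-1,4-dioxohex-5-en-3-yl acetate | O=CC[C@](C)(OC(C)=O)C(=O)C=C | intermediate
16 | tert-butyl (2Z)-3-[(4S,5S)-5-[(2S,3E,6S)-6-acetoxy-6-methyl-5,8-dioxooct-3-en-2-yl]-2,2-dimethyl-1,3-dioxolan-4-yl]-2-(bromomethyl)prop-2-enoate | O=CC[C@](C)(OC(C)=O)C(=O)/C=C/[C@H](C)[C@@H]1OC(C)(C)O[C@H]1/C=C(\CBr)C(=O)OC(C)(C)C | intermediate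
17 | allylchromium dichloride of 16 (CrCl2 in place of Br on C13) | O=CC[C@](C)(OC(C)=O)C(=O)/C=C/[C@H](C)[C@@H]1OC(C)(C)O[C@H]1/C=C(\C[Cr](Cl)Cl)C(=O)OC(C)(C)C | intermediate
18 | tert-butyl 2-[(1R,2R,4S,6E,8S,9S,10S)-4-acetoxy-2-hydroxy-9,10-(isopropylidenedioxy)-4,8-dimethyl-5-oxocyclodec-6-en-1-yl]prop-2-enoate | C=C(C(=O)OC(C)(C)C)[C@H]1[C@@H]2OC(C)(C)O[C@H]2[C@@H](C)/C=C/C(=O)[C@@](C)(OC(C)=O)C[C@H]1O | intermediate
19 | tert-butyl 2-[(1R,2R,4S,6E,8S,9S,10S)-4-acetoxy-9,10-(isopropylidenedioxy)-4,8-dimethyl-2-{[(2Z)-2-methylbut-2-enoyl]oxy}-5-oxocyclodec-6-en-1-yl]prop-2-enoate | C=C(C(=O)OC(C)(C)C)[C@H]1[C@@H]2OC(C)(C)O[C@H]2[C@@H](C)/C=C/C(=O)[C@@](C)(OC(C)=O)C[C@H]1OC(=O)/C(C)=C\C | intermediate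
20 | 2-[(1S,2R,4S,6E,8S,9S,10S)-4-acetoxy-9,10-dihydroxy-4,8-dimethyl-2-{[(2Z)-2-methylbut-2-enoyl]oxy}-5-oxocyclodec-6-en-1-yl]prop-2-enoic acid | C=C(C(=O)O)[C@H]1[C@H](O)[C@@H](O)[C@@H](C)/C=C/C(=O)[C@@](C)(OC(C)=O)C[C@H]1OC(=O)/C(C)=C\C | intermediate
21 | CNP0259154.2, (4S,5S,6S,7R,8R,10S)-10-acetoxy-8-angeloyloxy-5-hydroxy-1-oxogermacra-2(E),11(13)-dien-12,6-olide | C=C1C(=O)O[C@@H]2[C@@H](O)[C@@H](C)/C=C/C(=O)[C@@](C)(OC(C)=O)C[C@@H](OC(=O)/C(C)=C\C)[C@@H]12 | target

**Totals and risks**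

Total steps: 15. Longest linear sequence: 10 (steps 6–11, then 12–15); the west branch is 5 steps (1–5).

Most likely to fail:

Step 13 (ring closure). The ten-membered ring may close poorly, the facial or syn selectivity may erode inside the macrocyclic transition state, and CrCl2 might attack the α-acetoxy ketone. Fallback: set out from 6 and 15 and join them first by an intermolecular indium-mediated Barbier allylation (indium powder, THF/H2O, 23 °C), where the same Z-geometry and C6–O control act in an open-chain setting, to give tert-butyl (3R,4R,6S)-6-acetoxy-3-[(4S,5S)-5-[(2S)-but-3-en-2-yl]-2,2-dimethyl-1,3-dioxolan-4-yl]-4-hydroxy-6-methyl-2-methylidene-7-oxonon-8-enoate F1. Esterify its C8 hydroxyl as in step 14 to give tert-butyl (3R,4R,6S)-6-acetoxy-3-[(4S,5S)-5-[(2S)-but-3-en-2-yl]-2,2-dimethyl-1,3-dioxolan-4-yl]-6-methyl-2-methylidene-4-{[(2Z)-2-methylbut-2-enoyl]oxy}-7-oxonon-8-enoate F2. Then close the ring by ring-closing metathesis (second-generation Grubbs catalyst RuCl2(PCy3)(H2IMes)(=CHPh), toluene, 80 °C, 1 mM), which comes back to the route at 19.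

Step 12 (cross-metathesis). Aldehyde 15 is a β-acetoxy aldehyde and a vinyl ketone, so it may lose acetic acid or polymerise during a slow coupling with the α-branched alkene 6. Fallback: set out from 15 and mask the aldehyde at once (HC(OMe)3, pyridinium p-toluenesulfonate, CH2Cl2, 0 °C) as (3S)-1,1-dimethoxy-3-methyl-4-oxohex-5-en-3-yl acetate F3, which can be used in excess and recovered. Cross-metathesis of F3 with 6 under the step 12 conditions gives tert-butyl (2Z)-3-[(4S,5S)-5-[(2S,3E,6S)-6-acetoxy-8,8-dimethoxy-6-methyl-5-oxooct-3-en-2-yl]-2,2-dimethyl-1,3-dioxolan-4-yl]-2-(bromomethyl)prop-2-enoate F4. Unmasking with LiBF4 in wet MeCN (the acetonide survives) comes back to the route at 16, so the aldehyde appears only just before ring closure.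

Step 14 (angeloylation). The C8 alcohol is hindered, it may sit partly as a hemiketal with the C1 ketone, angelate can isomerise to tiglate, and the C10 acetyl could migrate under base. Fallback: set out from 18 and acylate with the unhindered 2-[bis(2,2,2-trifluoroethoxy)phosphoryl]propanoic acid (DCC, DMAP cat., CH2Cl2, 0 °C) to give tert-butyl 2-[(1R,2R,4S,6E,8S,9S,10S)-4-acetoxy-2-({2-[bis(2,2,2-trifluoroethoxy)phosphoryl]propanoyl}oxy)-9,10-(isopropylidenedioxy)-4,8-dimethyl-5-oxocyclodec-6-en-1-yl]prop-2-enoate F5. A Still–Gennari olefination with acetaldehyde (KN(SiMe3)2, 18-crown-6, THF, −78 °C) then builds the Z-configured 2-methylbut-2-enoate on the molecule and comes back to the route at 19.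

**Further compounds**
F1 | step 13 | tert-butyl (3R,4R,6S)-6-acetoxy-3-[(4S,5S)-5-[(2S)-but-3-en-2-yl]-2,2-dimethyl-1,3-dioxolan-4-yl]-4-hydroxy-6-methyl-2-methylidene-7-oxonon-8-enoate | C=C[C@H](C)[C@@H]1OC(C)(C)O[C@H]1[C@H](C(=C)C(=O)OC(C)(C)C)[C@H](O)C[C@](C)(OC(C)=O)C(=O)C=C
F2 | step 13 | tert-butyl (3R,4R,6S)-6-acetoxy-3-[(4S,5S)-5-[(2S)-but-3-en-2-yl]-2,2-dimethyl-1,3-dioxolan-4-yl]-6-methyl-2-methylidene-4-{[(2Z)-2-methylbut-2-enoyl]oxy}-7-oxonon-8-enoate | C=C[C@H](C)[C@@H]1OC(C)(C)O[C@H]1[C@H](C(=C)C(=O)OC(C)(C)C)[C@H](OC(=O)/C(C)=C\C)C[C@](C)(OC(C)=O)C(=O)C=C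
F3 | step 12 | (3S)-1,1-dimethoxy-3-methyl-4-oxohex-5-en-3-yl acetate | COC(OC)C[C@](C)(OC(C)=O)C(=O)C=C
F4 | step 12 | tert-butyl (2Z)-3-[(4S,5S)-5-[(2S,3E,6S)-6-acetoxy-8,8-dimethoxy-6-methyl-5-oxooct-3-en-2-yl]-2,2-dimethyl-1,3-dioxolan-4-yl]-2-(bromomethyl)prop-2-enoate | COC(OC)C[C@](C)(OC(C)=O)C(=O)/C=C/[C@H](C)[C@@H]1OC(C)(C)O[C@H]1/C=C(\CBr)C(=O)OC(C)(C)C
F5 | step 14 | tert-butyl 2-[(1R,2R,4S,6E,8S,9S,10S)-4-acetoxy-2-({2-[bis(2,2,2-trifluoroethoxy)phosphoryl]propanoyl}oxy)-9,10-(isopropylidenedioxy)-4,8-dimethyl-5-oxocyclodec-6-en-1-yl]prop-2-enoate | C=C(C(=O)OC(C)(C)C)[C@H]1[C@@H]2OC(C)(C)O[C@H]2[C@@H](C)/C=C/C(=O)[C@@](C)(OC(C)=O)C[C@H]1OC(=O)C(C)P(=O)(OCC(F)(F)F)OCC(F)(F)F
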